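## The problem

Atom labels used throughout: butenolide C1 (carbonyl) to C4, exocyclic CH C5, CH(CH3) C6, cyclopentane C7–C10 (methyl on C10), spiro carbon C11, cyclohexene C12–C16 (C13=C14, methyl on C14, acyloxy on C15).

Target 32 is a spiro[4.5]dec-8-ene in which the quaternary carbon C11 joins a cyclopentane and a cyclohexene and is flanked on the five-membered ring by two tertiary stereocentres, C7 and C10. Five stereocentres must be set (C6, C7, C10, C11, C15), together with the Z geometry of the C4=C5 enol-lactone double bond. Only C7, C10 and C11 sit close enough on one ring to steer each other. C6 lies on a freely rotating bond and C15 on the far side of the six-membered ring, so both need reagent control. The fragile groups are the γ-alkylidene butenolide (opened or isomerised by base and nucleophiles) and the secondary allylic 3-phenylpropanoate at C15 (saponification, ionisation). Neither should meet enolate or hydride chemistry. The structural opening is that C11 is β to C15 and bonded to C7, and C7 carries the two-carbon arm C6–C5. With C15 as a ketone and C5 as an ester, C11 is the β-carbon of a cyclohex-2-enone and C7 the β-carbon of an enoate, three atoms (C10, C9, C8) apart. A reductive β,β-coupling of these two carbons closes the cyclopentane and creates the spiro centre in one step, with C10 as the only resident stereocentre.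

## Retrosynthesis

**Butenolide (C3–C4 and O–C4).** The alkylidene butenolide is removed first because it is the least robust part of 32. The cut gives terminal alkyne 27 and (2Z)-3-iodo-2-methylprop-2-enoic acid 30. Forward, a Sonogashira coupling gives enynoic acid 31, which closes 5-exo-dig in the same flask. The neighbouring cut at C4=C5 (aldol-type condensation of a methylbutenolide with a C5 aldehyde, then dehydration) leaves the alkene geometry to thermodynamics. The chosen cut fixes Z by anti addition of the carboxylate across the alkyne and runs at room temperature with a tertiary amine, which the C15 ester tolerates. Acid 30 goes back through alcohol 29 to prop-2-yn-1-ol 28.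

**C15 ester and alkyne (C15–O acyl bond, then C4).** Ester 27 comes from alcohol 25 and 3-phenylpropanoyl chloride 26, and 25 from silyl ether 24. The acyl group is placed after all enolate, hydride and carbonate–methanol steps, so the hydroxyl travels as a silyl ether from 16 to 24. Alkyne 24 is traced to aldehyde 23 by removing C4 (one-carbon homologation). The forward step must not epimerise C6, which is α to the aldehyde.

**C6 methyl (C6–CH3).** Aldehyde 23 comes from alcohol 22, and 22 from imide 21 by reductive removal of the auxiliary. Cutting C6–CH3 leads to the unbranched imide 20, made from acid 17 and oxazolidinone 18 through anhydride 19, and 17 from ester 16. Cutting C6–C7 instead would mean coupling at a ring carbon beside the quaternary centre. The methyl cut reduces the problem to an enolate alkylation, and the auxiliary is needed because C6 is outside the ring. The forward step has to override whatever facial bias C7 and C11 impose.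

**Cyclohexene adjustment (C15–H, C13=C14, C14–CH3).** Silyl ether 16 comes from allylic alcohol 15, 15 from enone 14 by enantioselective reduction, 14 from ketone 12 through enol ether 13, and 12 from the plain spiro ketone 11 by methylation. These changes come before the side-chain work for two reasons. Kinetic enolisation of 11 distinguishes C14 from the neopentyl C16. And the ketone must be gone before a C6 enolate is made.

**Key cut (C7–C11).** Keto ester 11 opens to enone–enoate 10. Of the four ring bonds at the spiro carbon, this is the one that makes both termini β-carbons of acceptors, so no leaving group, tin hydride or stoichiometric metal is needed. The precursor is an acyclic chain on a cyclohexenone with a single stereocentre. The forward reaction must form a quaternary carbon and set C7 and C11 from C10 alone.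

**Enoate and enone (C6=C7; the ring as a reduced anisole).** Enoate 10 comes from aldehyde 8 and ylide 9, and 8 from alcohol 7. The 3-substituted cyclohexenone of 7 is a Birch-reduced and hydrolysed 3-alkylanisole (5, through dihydroanisole 6). Adding a side-chain organometallic to a 3-alkoxycyclohexenone would place the metal on the stereogenic carbon C10 and lose its configuration. In the arene, C10 is a configurationally stable benzylic centre.

**C10 (C10–H, then C9=C10).** Alcohol 5 comes from acid 4, and 4 from the β,γ-unsaturated acid 3 by asymmetric hydrogenation. Acid 3 comes from 1-(3-methoxyphenyl)ethan-1-one 1 and phosphonium salt 2 by Wittig olefination. The stereocentre is thus made in the second step, from two commercial materials, with a catalyst.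

## Roads not taken

**Alternative 1:** Cut C14–C15 and close the cyclohexene last by an intramolecular Nozaki–Hiyama–Kishi reaction. The precursor is 2-[(1S,2S)-1-[(2Z)-3-iodobut-2-en-1-yl]-2-methyl-5-oxocyclopentyl]acetaldehyde A1. CrCl2 with catalytic NiCl2 in DMF would convert the Z-iodide into an alkenylchromium that adds to the aldehyde, giving (4S,5S,7S)-7-hydroxy-4,8-dimethylspiro[4.5]dec-8-en-1-one A2.
- Merits: the C13=C14 alkene, the C14 methyl and the C15 hydroxyl all arrive in the ring closure, so the three adjustment steps of the chosen route (steps 8–10) are not needed. The reaction is aldehyde-selective and tolerates the ketone. On ring functionalisation this road is better.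
- Weak points: the quaternary C11 with two different arms must already stand beside C10, which means two stereocontrolled alkylations of a cyclopentanone. The C15 configuration would come from substrate control 1,3 to the quaternary centre, with no clear bias. Several equivalents of a divalent chromium salt are consumed. Most seriously, the C7 ketone of A2 must still become C7–H with the branched C6 arm, two adjacent centres on a neopentyl carbon with no handle for control.
- Comparison: the chosen plan delivers C7 with its arm and its relative configuration in the ring-forming step and has reagent control at C15.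

**Alternative 2:** Cut C10–CH3 and C11–C12 in one flask. CH3MgBr with catalytic CuBr·SMe2 and a chiral ferrocenyl diphosphine would add methyl to C10 of tert-butyl 2-(5-oxocyclopent-1-en-1-yl)acetate A3, and allyl iodide would trap the magnesium enolate at C11. The product is tert-butyl 2-[(1S,2S)-2-methyl-5-oxo-1-(prop-2-en-1-yl)cyclopentyl]acetate A4.
- Merits: two stereocentres, one of them the quaternary carbon, from an achiral enone with a catalyst. The allyl group enters anti to the new methyl, which is the relationship the target needs (C12 trans to the C10 methyl). That rule is firmer than the allylic strain argument behind the chosen key step, and this is a real advantage.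
- Weak points: α-substituted cyclopentenones are slow and less selective in copper-catalysed Grignard additions. The magnesium enolate is a poor alkylation partner, and O-allylation and proton exchange with the acidic ester arm compete. No ring closes, so the cyclohexene must still be built from the two arms (in effect the closure of Alternative 1), and the C6/C7 problem at the ketone remains.
- Comparison: the chosen plan sets against the firmer C11 rule a catalytic hydrogenation for C10, a ring closure and a fully elaborated C7 in one step.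

**Alternative 3:** Cut C10–C11 instead of C7–C11. Fe(acac)3 and PhSiH3 in ethanol would transfer a hydrogen atom to the terminal alkene carbon of 3-[(2S,3R)-1-(tert-butyldimethylsilyloxy)-2-methylhept-6-en-3-yl]cyclohex-2-en-1-one A5. The secondary C10 radical would add 5-exo to the enone β-carbon C11, giving (1R,4S,5S)-1-[(2S)-1-(tert-butyldimethylsilyloxy)propan-2-yl]-4-methylspiro[4.5]decan-7-one A6.
- Merits: the same ring and the same acceptor, under neutral conditions and without a cell. C6 and C7 are already in place in A5, so A6 carries all four contiguous centres and the late C6 alkylation of the chosen route disappears. On the C6 problem this road is better.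
- Weak points: the cyclisation must set both C10 and C11 from C7, and C10 arises from a planar secondary radical whose methyl can point either way. A5 needs its own asymmetric construction of the C6/C7 pair next to an enone, where C7 is γ to the carbonyl and epimerisable through the dienolate. The way to the cyclisation substrate is therefore longer.
- Comparison: the chosen plan fixes C10 absolutely before the ring closes and reaches its cyclisation substrate in six steps, but it pays for this with the four-step auxiliary sequence for C6.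

Key step: step 7

## Route

Assumptions (remarks on the chemistry):
- In step 2 the ligand antipode is the one that delivers the 4S acid.
- Compound 12 is carried as a mixture of C14 epimers, since C14 becomes trigonal in step 9.
- Acid 30 is prepared (steps 20 and 21) and not purchased.

Step 1
Reactants: 1 1-(3-methoxyphenyl)ethan-1-one; 2 (2-carboxyethyl)triphenylphosphonium bromide
Product: 3 (3E)-4-(3-methoxyphenyl)pent-3-enoic acid
Conditions: NaN(SiMe3)2 (2.2 equiv), THF, 0 °C to reflux; aqueous HCl work-up; recrystallisation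
Reagents that add atoms: none
Why: Wittig olefination of an aryl methyl ketone with the carboxylate-bearing ylide; the acid is crystalline, which should allow the E isomer (aryl trans to the CH2CO2H arm) to be brought to geometric purity before hydrogenation.

Step 2
Reactants: 3 (3E)-4-(3-methoxyphenyl)pent-3-enoic acid
Product: 4 (4S)-4-(3-methoxyphenyl)pentanoic acid
Conditions: H2 (6 atm), [Ir(cod)(L)]BArF (0.5 mol%; L = SIPHOX spiro phosphine–oxazoline with like axial and central descriptors, enantiomer chosen for the configuration of 4; cod = 1,5-cyclooctadiene, BArF = B[3,5-(CF3)2C6H3]4), Et3N (0.5 equiv), MeOH, rt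
Reagents that add atoms: none
Why: Carboxylate-directed iridium-catalysed asymmetric hydrogenation of an (E)-4-aryl-pent-3-enoic acid, a substrate class for which spiro phosphine–oxazoline iridium catalysts are established; the catalyst selects the alkene face and so sets C10 (4S), the centre that later directs C7 and C11.

Step 3
Reactants: 4 (4S)-4-(3-methoxyphenyl)pentanoic acid
Product: 5 (4S)-4-(3-methoxyphenyl)pentan-1-ol
Conditions: LiAlH4, THF, 0 °C to rt
Reagents that add atoms: none
Why: Hydride reduction of the carboxylic acid to the primary alcohol; the benzylic centre is not involved.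

Step 4
Reactants: 5 (4S)-4-(3-methoxyphenyl)pentan-1-ol
Product: 7 3-[(2S)-5-hydroxypentan-2-yl]cyclohex-2-en-1-one, via dihydroanisole 6 (not isolated)
Conditions: Li, NH3 (l), t-BuOH, THF, −78 to −33 °C; then 1 M HCl, THF, rt
Reagents that add atoms: water, O
Why: Birch reduction of a 3-alkylanisole leaves the methoxy- and alkyl-bearing carbons on the two remaining double bonds; hydrolysis of the enol ether and migration of the alkene into conjugation give the 3-substituted cyclohex-2-enone. C10 is not deprotonated under these conditions, and the acid is kept dilute so that γ-enolisation towards C10 should not occur.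

Step 5
Reactants: 7 3-[(2S)-5-hydroxypentan-2-yl]cyclohex-2-en-1-one
Product: 8 (4S)-4-(3-oxocyclohex-1-en-1-yl)pentanal
Conditions: Dess–Martin periodinane, NaHCO3, CH2Cl2, 0 °C to rt
Reagents that add atoms: none
Why: Dess–Martin oxidation of the primary alcohol under buffered, non-enolising conditions; the enone is inert.

Step 6
Reactants: 8 (4S)-4-(3-oxocyclohex-1-en-1-yl)pentanal; 9 methyl 2-(triphenyl-λ5-phosphanylidene)acetate
Product: 10 methyl (2E,6S)-6-(3-oxocyclohex-1-en-1-yl)hept-2-enoate
Conditions: CH2Cl2, rt
Reagents that add atoms: none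
Why: Wittig olefination with a stabilised ylide, which should give the E enoate and react only with the aldehyde, not with the conjugated ketone.

Step 7
Reactants: 10 methyl (2E,6S)-6-(3-oxocyclohex-1-en-1-yl)hept-2-enoate
Product: 11 methyl 2-[(1R,4S,5S)-4-methyl-7-oxospiro[4.5]decan-1-yl]acetate
Conditions: constant-current electrolysis (about 2 F/mol), Pb cathode, Pt anode, divided cell, Et4NOTs (0.1 M), MeCN–H2O (9:1), CH2(CO2Me)2 (2 equiv), rt
Reagents that add atoms: none
Why: One-electron reduction at the cathode converts the cyclohexenone of 10 (the more easily reduced electrophore) into a radical anion with spin density at C11, which adds 5-exo-trig to the enoate β-carbon C7; the α-ester radical at C6 then takes a second electron and the two enolate sites are protonated by dimethyl malonate, so the net change is two hydrogens and the C7–C11 bond. The closest known reaction type is the electroreductive cyclisation (electrohydrocyclisation) of enones tethered to α,β-unsaturated esters, which is known to create quaternary carbons; should the enoate accept the first electron instead, the same β,β-bond results. The cyclopentane closes in the 5-exo mode, the only one open to a three-atom tether (C10, C9, C8), and because C11 is the enone β-carbon the new ring is spiro-fused to the cyclohexanone. C7 is controlled by C10: in the chair-like transition state the C10 methyl is pseudo-equatorial and the enoate arm ends trans to it (1R). C11 is also controlled by C10: about the C10–C11 bond the methyl and C9 are expected to flank the vinylic C16–H, which has one in-plane hydrogen, in preference to the C12 methylene, whose two hydrogens would eclipse them (allylic 1,2-strain), so C16 should end cis to the methyl (5S). The step needs intramolecular coupling to win over hydrodimerisation and plain saturation, which the short tether, moderate dilution and the proton donor secure; the donor also keeps the catholyte from becoming basic enough to epimerise C10 through the dienolate.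

Step 8
Reactants: 11 methyl 2-[(1R,4S,5S)-4-methyl-7-oxospiro[4.5]decan-1-yl]acetate
Product: 12 methyl 2-[(1R,4S,5S)-4,8-dimethyl-7-oxospiro[4.5]decan-1-yl]acetate (C8 epimers; C8 is C14)
Conditions: LiN(iPr)2 (1.05 equiv), THF, −78 °C; CH3I, −78 to −30 °C
Reagents that add atoms: iodomethane, CI
Why: Kinetic enolate alkylation; deprotonation should occur at C14, the ketone α-methylene remote from the quaternary C11 (C16 is neopentyl), and faster than at the less acidic ester α-carbon. The C14 configuration is immaterial.

Step 9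
Reactants: 12 methyl 2-[(1R,4S,5S)-4,8-dimethyl-7-oxospiro[4.5]decan-1-yl]acetate
Product: 14 methyl 2-[(1R,4S,5S)-4,8-dimethyl-7-oxospiro[4.5]dec-8-en-1-yl]acetate, via trimethylsilyl enol ether 13 (not isolated)
Conditions: Me3SiCl, NaI, Et3N, MeCN, rt; then Pd(OAc)2 (1.1 equiv), MeCN, rt
Reagents that add atoms: none
Why: Equilibrating silylation (Me3SiI formed in the flask) should give the more substituted enol ether at C14=C15, and Saegusa–Ito oxidation (oxa-π-allyl palladium enolate, β-hydride elimination from C13) gives the 2-methyl enone. Any C15=C16 enol ether cannot dehydrogenate, because C11 bears no hydrogen, and reverts to 12 on work-up.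

Step 10
Reactants: 14 methyl 2-[(1R,4S,5S)-4,8-dimethyl-7-oxospiro[4.5]dec-8-en-1-yl]acetate
Product: 15 methyl 2-[(1R,4S,5S,7S)-7-hydroxy-4,8-dimethylspiro[4.5]dec-8-en-1-yl]acetate
Conditions: (R)-2-methyl-CBS-oxazaborolidine (0.2 equiv), BH3·SMe2, THF, −20 °C
Reagents that add atoms: none
Why: Corey–Bakshi–Shibata reduction; the catalyst differentiates the large α-methylvinyl flank (C14) from the small methylene flank (C16), and the (R) catalyst should deliver hydride to the face that gives the 7S (C15) allylic alcohol. The ester is inert at this temperature.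

Step 11
Reactants: 15 methyl 2-[(1R,4S,5S,7S)-7-hydroxy-4,8-dimethylspiro[4.5]dec-8-en-1-yl]acetate
Product: 16 methyl 2-[(1R,4S,5S,7S)-7-{[tert-butyl(dimethyl)silyl]oxy}-4,8-dimethylspiro[4.5]dec-8-en-1-yl]acetate
Conditions: t-BuMe2SiOTf, 2,6-lutidine, CH2Cl2, −78 to 0 °C
Reagents that add atoms: tert-butyldimethylsilyl trifluoromethanesulfonate, CC(C)(C)[Si](C)(C)OS(=O)(=O)C(F)(F)F
Why: Silylation of the hindered secondary allylic alcohol with the silyl triflate; the O–H bond reacts, so C15 keeps its configuration. The ether masks the hydroxyl through the enolate, hydride and carbonate steps that follow.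

Step 12
Reactants: 16 methyl 2-[(1R,4S,5S,7S)-7-{[tert-butyl(dimethyl)silyl]oxy}-4,8-dimethylspiro[4.5]dec-8-en-1-yl]acetate
Product: 17 2-[(1R,4S,5S,7S)-7-{[tert-butyl(dimethyl)silyl]oxy}-4,8-dimethylspiro[4.5]dec-8-en-1-yl]acetic acid
Conditions: LiOH, THF–MeOH–H2O, rt; 1 M HCl to pH 4 at 0 °C
Reagents that add atoms: lithium hydroxide, [Li+].[OH-]
Why: Saponification of the unhindered methyl ester; the silyl ether and the trisubstituted alkene are stable to aqueous hydroxide at room temperature.

Step 13
Reactants: 17 2-[(1R,4S,5S,7S)-7-{[tert-butyl(dimethyl)silyl]oxy}-4,8-dimethylspiro[4.5]dec-8-en-1-yl]acetic acid; 18 (4S)-4-benzyl-1,3-oxazolidin-2-one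
Product: 20 (4S)-4-benzyl-3-{2-[(1R,4S,5S,7S)-7-{[tert-butyl(dimethyl)silyl]oxy}-4,8-dimethylspiro[4.5]dec-8-en-1-yl]acetyl}-1,3-oxazolidin-2-one, via pivalic mixed anhydride 19 (not isolated)
Conditions: t-BuCOCl, Et3N, THF, −20 °C; then 18, LiCl, rt
Reagents that add atoms: none
Why: N-Acylation of the oxazolidinone through the pivalic mixed anhydride with LiCl/Et3N activation; the nucleophile attacks the less hindered acyl carbon of the anhydride.

Step 14
Reactants: 20 (4S)-4-benzyl-3-{2-[(1R,4S,5S,7S)-7-{[tert-butyl(dimethyl)silyl]oxy}-4,8-dimethylspiro[4.5]dec-8-en-1-yl]acetyl}-1,3-oxazolidin-2-one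
Product: 21 (4S)-4-benzyl-3-{(2S)-2-[(1R,4S,5S,7S)-7-{[tert-butyl(dimethyl)silyl]oxy}-4,8-dimethylspiro[4.5]dec-8-en-1-yl]propanoyl}-1,3-oxazolidin-2-one
Conditions: NaN(SiMe3)2 (1.1 equiv), THF, −78 °C; CH3I, −78 to −40 °C
Reagents that add atoms: iodomethane, CI
Why: Evans asymmetric alkylation; the chelated Z-enolate is screened on one face by the C4 benzyl group and iodomethane enters from the other, which for the (4S) auxiliary gives the 2S acyl unit, the C6 configuration of 32.

Step 15
Reactants: 21 (4S)-4-benzyl-3-{(2S)-2-[(1R,4S,5S,7S)-7-{[tert-butyl(dimethyl)silyl]oxy}-4,8-dimethylspiro[4.5]dec-8-en-1-yl]propanoyl}-1,3-oxazolidin-2-one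
Product: 22 (2S)-2-[(1R,4S,5S,7S)-7-{[tert-butyl(dimethyl)silyl]oxy}-4,8-dimethylspiro[4.5]dec-8-en-1-yl]propan-1-ol
Conditions: LiBH4, MeOH (1 equiv), Et2O, 0 °C
Reagents that add atoms: none
Why: Reductive cleavage at the exocyclic imide carbonyl gives the primary alcohol and frees the auxiliary; no enolate is formed, so C6 is preserved.

Step 16
Reactants: 22 (2S)-2-[(1R,4S,5S,7S)-7-{[tert-butyl(dimethyl)silyl]oxy}-4,8-dimethylspiro[4.5]dec-8-en-1-yl]propan-1-ol
Product: 23 (2S)-2-[(1R,4S,5S,7S)-7-{[tert-butyl(dimethyl)silyl]oxy}-4,8-dimethylspiro[4.5]dec-8-en-1-yl]propanal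
Conditions: Dess–Martin periodinane, NaHCO3, CH2Cl2, 0 °C
Reagents that add atoms: none
Why: Dess–Martin oxidation under buffered conditions; the α-branched aldehyde is used at once to avoid epimerisation at C6.

Step 17
Reactants: 23 (2S)-2-[(1R,4S,5S,7S)-7-{[tert-butyl(dimethyl)silyl]oxy}-4,8-dimethylspiro[4.5]dec-8-en-1-yl]propanal
Product: 24 tert-butyl{[(1R,4S,5S,7S)-1-[(2S)-but-3-yn-2-yl]-4,8-dimethylspiro[4.5]dec-8-en-7-yl]oxy}dimethylsilane
Conditions: dimethyl (1-diazo-2-oxopropyl)phosphonate, K2CO3, MeOH, 0 °C to rt
Reagents that add atoms: dimethyl (1-diazo-2-oxopropyl)phosphonate, CC(=O)C(=[N+]=[N-])P(=O)(OC)OC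
Why: Seyferth–Gilbert homologation in its Ohira–Bestmann form turns the C5 aldehyde into the C5≡C4 terminal alkyne; the carbonate–methanol medium is mild enough that α-branched aldehydes normally keep their configuration.

Step 18
Reactants: 24 tert-butyl{[(1R,4S,5S,7S)-1-[(2S)-but-3-yn-2-yl]-4,8-dimethylspiro[4.5]dec-8-en-7-yl]oxy}dimethylsilane
Product: 25 (1R,4S,5S,7S)-1-[(2S)-but-3-yn-2-yl]-4,8-dimethylspiro[4.5]dec-8-en-7-ol
Conditions: Bu4NF, THF, rt
Reagents that add atoms: none
Why: Fluoride cleavage of the silyl ether; the terminal alkyne and all stereocentres are untouched.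

Step 19
Reactants: 25 (1R,4S,5S,7S)-1-[(2S)-but-3-yn-2-yl]-4,8-dimethylspiro[4.5]dec-8-en-7-ol; 26 3-phenylpropanoyl chloride
Product: 27 (1R,4S,5S,7S)-1-[(2S)-but-3-yn-2-yl]-4,8-dimethylspiro[4.5]dec-8-en-7-yl 3-phenylpropanoate
Conditions: pyridine, DMAP (0.1 equiv), CH2Cl2, 0 °C to rt
Reagents that add atoms: none
Why: DMAP-catalysed acylation of the secondary allylic alcohol; the C15–O bond is not broken, so the configuration is retained.

Step 20
Reactants: 28 prop-2-yn-1-ol
Product: 29 (2Z)-3-iodo-2-methylprop-2-en-1-ol
Conditions: CH3MgBr (2.5 equiv), CuI (10 mol%), THF, −10 °C to rt; then I2, −10 °C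
Reagents that add atoms: methylmagnesium bromide, C[Mg]Br; iodine, II
Why: Alkoxide-directed copper-catalysed anti-carbomagnesiation places methyl on C2 and magnesium on C3 cis to the CH2O group in a five-membered chelate; iodinolysis with retention gives the Z iodide.

Step 21
Reactants: 29 (2Z)-3-iodo-2-methylprop-2-en-1-ol
Product: 30 (2Z)-3-iodo-2-methylprop-2-enoic acid
Conditions: TEMPO (0.2 equiv), PhI(OAc)2 (2.2 equiv), MeCN–H2O (1:1), rt
Reagents that add atoms: water, O
Why: Oxoammonium-mediated oxidation of the primary allylic alcohol through the aldehyde hydrate to the acid; the near-neutral medium should leave the Z vinyl iodide unchanged.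

Step 22
Reactants: 27 (1R,4S,5S,7S)-1-[(2S)-but-3-yn-2-yl]-4,8-dimethylspiro[4.5]dec-8-en-7-yl 3-phenylpropanoate; 30 (2Z)-3-iodo-2-methylprop-2-enoic acid
Product: 32 (1R,4S,5S,7S)-4,8-dimethyl-1-{(2S)-1-[(2Z)-4-methyl-5-oxofuran-2(5H)-ylidene]propan-2-yl}spiro[4.5]dec-8-en-7-yl 3-phenylpropanoate, via enynoic acid 31 (not isolated)
Conditions: Pd(PPh3)4 (5 mol%), CuI (10 mol%), Et3N (4 equiv), MeCN, rt, dark
Reagents that add atoms: none
Why: Sonogashira coupling joins the alkyne terminus C4 to C3 of the Z-iodo acid, and the cis carboxylate then adds 5-exo-dig across the metal-activated alkyne (tandem cross-coupling–lactonisation). Anti addition places the ring oxygen and C6 on the same side of C4=C5, which is the Z geometry of 32; the amine base at room temperature leaves the C15 ester intact.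

## Compound list

1 | 1-(3-methoxyphenyl)ethan-1-one | CC(=O)c1cccc(OC)c1 | starting material
2 | (2-carboxyethyl)triphenylphosphonium bromide | OC(=O)CC[P+](c1ccccc1)(c1ccccc1)c1ccccc1.[Br-] | starting material
3 | (3E)-4-(3-methoxyphenyl)pent-3-enoic acid | C/C(=C\CC(=O)O)c1cccc(OC)c1 | intermediate
4 | (4S)-4-(3-methoxyphenyl)pentanoic acid | OC(=O)CC[C@H](C)c1cccc(OC)c1 | intermediate
5 | (4S)-4-(3-methoxyphenyl)pentan-1-ol | OCCC[C@H](C)c1cccc(OC)c1 | intermediate
6 | (4S)-4-(5-methoxycyclohexa-1,4-dien-1-yl)pentan-1-ol | COC1=CCC=C([C@@H](C)CCCO)C1 | intermediate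
7 | 3-[(2S)-5-hydroxypentan-2-yl]cyclohex-2-en-1-one | OCCC[C@H](C)C1=CC(=O)CCC1 | intermediate
8 | (4S)-4-(3-oxocyclohex-1-en-1-yl)pentanal | O=CCC[C@H](C)C1=CC(=O)CCC1 | intermediate
9 | methyl 2-(triphenyl-λ5-phosphanylidene)acetate | COC(=O)C=P(c1ccccc1)(c1ccccc1)c1ccccc1 | starting material
10 | methyl (2E,6S)-6-(3-oxocyclohex-1-en-1-yl)hept-2-enoate | COC(=O)/C=C/CC[C@H](C)C1=CC(=O)CCC1 | intermediate
11 | methyl 2-[(1R,4S,5S)-4-methyl-7-oxospiro[4.5]decan-1-yl]acetate | COC(=O)C[C@H]2CC[C@H](C)[C@@]23CCCC(=O)C3 | intermediate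
12 | methyl 2-[(1R,4S,5S)-4,8-dimethyl-7-oxospiro[4.5]decan-1-yl]acetate (C8 epimers) | COC(=O)C[C@H]2CC[C@H](C)[C@@]23CCC(C)C(=O)C3 | intermediate
13 | methyl 2-[(1R,4S,5S)-4,8-dimethyl-7-(trimethylsilyloxy)spiro[4.5]dec-7-en-1-yl]acetate | COC(=O)C[C@H]2CC[C@H](C)[C@@]23CCC(C)=C(O[Si](C)(C)C)C3 | intermediate
14 | methyl 2-[(1R,4S,5S)-4,8-dimethyl-7-oxospiro[4.5]dec-8-en-1-yl]acetate | COC(=O)C[C@H]2CC[C@H](C)[C@@]23CC=C(C)C(=O)C3 | intermediate
15 | methyl 2-[(1R,4S,5S,7S)-7-hydroxy-4,8-dimethylspiro[4.5]dec-8-en-1-yl]acetate | COC(=O)C[C@H]2CC[C@H](C)[C@@]23CC=C(C)[C@@H](O)C3 | intermediate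
16 | methyl 2-[(1R,4S,5S,7S)-7-{[tert-butyl(dimethyl)silyl]oxy}-4,8-dimethylspiro[4.5]dec-8-en-1-yl]acetate | COC(=O)C[C@H]2CC[C@H](C)[C@@]23CC=C(C)[C@@H](O[Si](C)(C)C(C)(C)C)C3 | intermediate
17 | 2-[(1R,4S,5S,7S)-7-{[tert-butyl(dimethyl)silyl]oxy}-4,8-dimethylspiro[4.5]dec-8-en-1-yl]acetic acid | OC(=O)C[C@H]2CC[C@H](C)[C@@]23CC=C(C)[C@@H](O[Si](C)(C)C(C)(C)C)C3 | intermediate
18 | (4S)-4-benzyl-1,3-oxazolidin-2-one | O=C1N[C@@H](Cc2ccccc2)CO1 | starting material
19 | 2-[(1R,4S,5S,7S)-7-{[tert-butyl(dimethyl)silyl]oxy}-4,8-dimethylspiro[4.5]dec-8-en-1-yl]acetic 2,2-dimethylpropanoic anhydride | CC(C)(C)C(=O)OC(=O)C[C@H]2CC[C@H](C)[C@@]23CC=C(C)[C@@H](O[Si](C)(C)C(C)(C)C)C3 | intermediate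
20 | (4S)-4-benzyl-3-{2-[(1R,4S,5S,7S)-7-{[tert-butyl(dimethyl)silyl]oxy}-4,8-dimethylspiro[4.5]dec-8-en-1-yl]acetyl}-1,3-oxazolidin-2-one | O=C1OC[C@H](Cc2ccccc2)N1C(=O)C[C@H]3CC[C@H](C)[C@@]34CC=C(C)[C@@H](O[Si](C)(C)C(C)(C)C)C4 | intermediate
21 | (4S)-4-benzyl-3-{(2S)-2-[(1R,4S,5S,7S)-7-{[tert-butyl(dimethyl)silyl]oxy}-4,8-dimethylspiro[4.5]dec-8-en-1-yl]propanoyl}-1,3-oxazolidin-2-one | O=C1OC[C@H](Cc2ccccc2)N1C(=O)[C@@H](C)[C@H]3CC[C@H](C)[C@@]34CC=C(C)[C@@H](O[Si](C)(C)C(C)(C)C)C4 | intermediate
22 | (2S)-2-[(1R,4S,5S,7S)-7-{[tert-butyl(dimethyl)silyl]oxy}-4,8-dimethylspiro[4.5]dec-8-en-1-yl]propan-1-ol | OC[C@@H](C)[C@H]3CC[C@H](C)[C@@]34CC=C(C)[C@@H](O[Si](C)(C)C(C)(C)C)C4 | intermediate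
23 | (2S)-2-[(1R,4S,5S,7S)-7-{[tert-butyl(dimethyl)silyl]oxy}-4,8-dimethylspiro[4.5]dec-8-en-1-yl]propanal | O=C[C@@H](C)[C@H]3CC[C@H](C)[C@@]34CC=C(C)[C@@H](O[Si](C)(C)C(C)(C)C)C4 | intermediate
24 | tert-butyl{[(1R,4S,5S,7S)-1-[(2S)-but-3-yn-2-yl]-4,8-dimethylspiro[4.5]dec-8-en-7-yl]oxy}dimethylsilane | C#C[C@@H](C)[C@H]3CC[C@H](C)[C@@]34CC=C(C)[C@@H](O[Si](C)(C)C(C)(C)C)C4 | intermediate
25 | (1R,4S,5S,7S)-1-[(2S)-but-3-yn-2-yl]-4,8-dimethylspiro[4.5]dec-8-en-7-ol | C#C[C@@H](C)[C@H]3CC[C@H](C)[C@@]34CC=C(C)[C@@H](O)C4 | intermediate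
26 | 3-phenylpropanoyl chloride | O=C(Cl)CCc1ccccc1 | starting material
27 | (1R,4S,5S,7S)-1-[(2S)-but-3-yn-2-yl]-4,8-dimethylspiro[4.5]dec-8-en-7-yl 3-phenylpropanoate | C#C[C@@H](C)[C@H]3CC[C@H](C)[C@@]34CC=C(C)[C@@H](OC(=O)CCc5ccccc5)C4 | intermediate
28 | prop-2-yn-1-ol | C#CCO | starting material
29 | (2Z)-3-iodo-2-methylprop-2-en-1-ol | C/C(CO)=C/I | intermediate
30 | (2Z)-3-iodo-2-methylprop-2-enoic acid | C/C(C(=O)O)=C/I | intermediate
31 | (2Z,6S)-6-[(1R,4S,5S,7S)-4,8-dimethyl-7-(3-phenylpropanoyloxy)spiro[4.5]dec-8-en-1-yl]-2-methylhept-2-en-4-ynoic acid | C/C(C(=O)O)=C/C#C[C@@H](C)[C@H]3CC[C@H](C)[C@@]34CC=C(C)[C@@H](OC(=O)CCc5ccccc5)C4 | intermediate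
32 | (1R,4S,5S,7S)-4,8-dimethyl-1-{(2S)-1-[(2Z)-4-methyl-5-oxofuran-2(5H)-ylidene]propan-2-yl}spiro[4.5]dec-8-en-7-yl 3-phenylpropanoate | CC1=C/C(=C/[C@@H](C)[C@H]2CC[C@H](C)[C@@]23CC=C(C)[C@@H](OC(=O)CCc2ccccc2)C3)OC1=O | target

## Step count and least certain steps

Total: 22 steps. Longest linear sequence: 20 steps (steps 1–19 and 22); steps 20 and 21 are the branch to acid 30.

**Step 7 (key step).** The most likely failure is facial selection at C11 in the 5-exo addition, because the preference for the C16–H over the C12 methylene beside the C10 methyl rests on a small allylic strain difference. Diversion of the radical anion into hydrodimerisation or plain saturation is a lesser risk. The fallback corrects the constitution instead of the configuration. The two arms of the six-membered ring differ only in where the oxygen sits, so a 1,3-carbonyl transposition turns the C11 epimer into the desired series. It sets out from 10.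
- Electrolysis that favours the other face gives the C11-epimeric keto ester methyl 2-[(1R,4S,5R)-4-methyl-7-oxospiro[4.5]decan-1-yl]acetate F1.
- Methylation as in step 8 gives the 8-methyl ketone F2.
- Enol silylation as in step 9 gives the trimethylsilyl enol ether F3, and Pd(OAc)2 gives the epimeric enone F4.
- Alkaline hydrogen peroxide (H2O2, NaOH, MeOH) gives the epoxy ketone F5.
- Wharton rearrangement (N2H4·H2O, AcOH, MeOH) gives the transposed allylic alcohol F6, which is 15 as a mixture of carbinol epimers.
- MnO2 in CH2Cl2 returns to the route at enone 14, and step 10 then sets C15.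

Both C11 epimers of the cyclisation therefore converge on 14.

**Step 2.** The most likely failure is incomplete discrimination of the alkene faces, made worse by any Z acid carried in 3. This would lower the optical purity of every later compound, since C10 is the only source of absolute configuration for C7 and C11. The fallback sets the centre by conjugate reduction of a geometrically secure α,β-unsaturated ester and then adds one carbon. It sets out from ketone 1.
- Horner–Wadsworth–Emmons olefination with triethyl phosphonoacetate (NaH, THF) gives ethyl (2E)-3-(3-methoxyphenyl)but-2-enoate F7, purified from its Z isomer by chromatography.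
- Copper hydride conjugate reduction (CuCl, NaOt-Bu, the Tol-BINAP antipode that gives the 3S product, polymethylhydrosiloxane, toluene) gives ethyl (3S)-3-(3-methoxyphenyl)butanoate F8.
- Saponification gives (3S)-3-(3-methoxyphenyl)butanoic acid F9.
- Arndt–Eistert homologation follows: oxalyl chloride gives (3S)-3-(3-methoxyphenyl)butanoyl chloride F10, diazomethane gives (4S)-1-diazo-4-(3-methoxyphenyl)pentan-2-one F11, and Wolff rearrangement (silver benzoate, Et3N, aqueous dioxane) returns to the route at acid 4.

**Step 10.** The most likely failure is poor facial selectivity. The small flank of the ketone (C16) is a methylene bound to a quaternary carbon, which reduces the steric contrast with the α-methylvinyl flank that the catalyst relies on. The fallback is substrate-controlled reduction followed by inversion. It sets out from enone 14.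
- NaBH4 with CeCl3·7H2O in MeOH (Luche reduction) should give mainly one carbinol epimer.
- If this is the 7R alcohol methyl 2-[(1R,4S,5S,7R)-7-hydroxy-4,8-dimethylspiro[4.5]dec-8-en-1-yl]acetate F12, Mitsunobu reaction with 4-nitrobenzoic acid (PPh3, diisopropyl azodicarboxylate) gives the inverted 4-nitrobenzoate F13.
- Methanolysis (K2CO3, MeOH) returns to the route at 15.

**Step 14.** The most likely failure is mismatched double stereodifferentiation. With the C7–H eclipsing the enolate, the quaternary C11 shields the face that the auxiliary leaves open, so both rate and facial selectivity may suffer. The fallback uses the ring's bias instead of opposing it, by forming the C6–H bond last. It sets out from ester 16.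
- LiN(iPr)2 and CH3I give the methyl ester methylated at C6 as an epimer mixture, methyl 2-[(1R,4S,5S,7S)-7-{[tert-butyl(dimethyl)silyl]oxy}-4,8-dimethylspiro[4.5]dec-8-en-1-yl]propanoate F14.
- Regeneration of the enolate (LiN(iPr)2, THF, −78 °C) and kinetic protonation with 2,6-di-tert-butylphenol should deliver hydrogen to the face remote from C11 and give the (2S) ester F15.
- LiAlH4 reduction returns to the route at alcohol 22.

**Step 22.** The most likely failures are loss of regiocontrol or stereocontrol in the lactonisation (6-endo closure, or isomerisation of the enol-lactone double bond) and oxidative dimerisation of the hindered alkyne before cross-coupling. The fallback builds the butenolide by C4–C5 bond formation. It sets out from aldehyde 23.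
- Vinylogous Mukaiyama aldol addition of 2-(tert-butyldimethylsilyloxy)-3-methylfuran (BF3·OEt2, CH2Cl2, −78 °C) gives the hydroxyalkyl butenolide F16.
- Methanesulfonyl chloride and Et3N give the methanesulfonate F17, and DBU eliminates it to the Z-alkylidene butenolide silyl ether F18.
- HF·pyridine gives the free C15 alcohol F19.
- Acylation with 26 (pyridine, DMAP) returns to the route at 32.

## Further compounds

F1 | step 7 | methyl 2-[(1R,4S,5R)-4-methyl-7-oxospiro[4.5]decan-1-yl]acetate | COC(=O)C[C@H]2CC[C@H](C)[C@]23CCCC(=O)C3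
F2 | step 7 | methyl 2-[(1R,4S,5R)-4,8-dimethyl-7-oxospiro[4.5]decan-1-yl]acetate (C8 epimers) | COC(=O)C[C@H]2CC[C@H](C)[C@]23CCC(C)C(=O)C3
F3 | step 7 | methyl 2-[(1R,4S,5R)-4,8-dimethyl-7-(trimethylsilyloxy)spiro[4.5]dec-7-en-1-yl]acetate | COC(=O)C[C@H]2CC[C@H](C)[C@]23CCC(C)=C(O[Si](C)(C)C)C3
F4 | step 7 | methyl 2-[(1R,4S,5R)-4,8-dimethyl-7-oxospiro[4.5]dec-8-en-1-yl]acetate | COC(=O)C[C@H]2CC[C@H](C)[C@]23CC=C(C)C(=O)C3
F5 | step 7 | methyl 2-[(1R,4S,5R)-8,9-epoxy-4,8-dimethyl-7-oxospiro[4.5]decan-1-yl]acetate (epoxide epimers) | COC(=O)C[C@H]2CC[C@H](C)[C@]23CC4OC4(C)C(=O)C3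
F6 | step 7 | methyl 2-[(1R,4S,5S)-7-hydroxy-4,8-dimethylspiro[4.5]dec-8-en-1-yl]acetate (C7 epimers) | COC(=O)C[C@H]2CC[C@H](C)[C@@]23CC=C(C)C(O)C3
F7 | step 2 | ethyl (2E)-3-(3-methoxyphenyl)but-2-enoate | CCOC(=O)/C=C(\C)c1cccc(OC)c1
F8 | step 2 | ethyl (3S)-3-(3-methoxyphenyl)butanoate | CCOC(=O)C[C@H](C)c1cccc(OC)c1
F9 | step 2 | (3S)-3-(3-methoxyphenyl)butanoic acid | OC(=O)C[C@H](C)c1cccc(OC)c1
F10 | step 2 | (3S)-3-(3-methoxyphenyl)butanoyl chloride | ClC(=O)C[C@H](C)c1cccc(OC)c1
F11 | step 2 | (4S)-1-diazo-4-(3-methoxyphenyl)pentan-2-one | [N-]=[N+]=CC(=O)C[C@H](C)c1cccc(OC)c1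
F12 | step 10 | methyl 2-[(1R,4S,5S,7R)-7-hydroxy-4,8-dimethylspiro[4.5]dec-8-en-1-yl]acetate | COC(=O)C[C@H]2CC[C@H](C)[C@@]23CC=C(C)[C@H](O)C3
F13 | step 10 | (1R,4S,5S,7S)-1-(2-methoxy-2-oxoethyl)-4,8-dimethylspiro[4.5]dec-8-en-7-yl 4-nitrobenzoate | COC(=O)C[C@H]2CC[C@H](C)[C@@]23CC=C(C)[C@@H](OC(=O)c4ccc(cc4)[N+](=O)[O-])C3
F14 | step 14 | methyl 2-[(1R,4S,5S,7S)-7-{[tert-butyl(dimethyl)silyl]oxy}-4,8-dimethylspiro[4.5]dec-8-en-1-yl]propanoate (C2 epimers) | COC(=O)C(C)[C@H]2CC[C@H](C)[C@@]23CC=C(C)[C@@H](O[Si](C)(C)C(C)(C)C)C3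
F15 | step 14 | methyl (2S)-2-[(1R,4S,5S,7S)-7-{[tert-butyl(dimethyl)silyl]oxy}-4,8-dimethylspiro[4.5]dec-8-en-1-yl]propanoate | COC(=O)[C@@H](C)[C@H]2CC[C@H](C)[C@@]23CC=C(C)[C@@H](O[Si](C)(C)C(C)(C)C)C3
F16 | step 22 | 5-{(2S)-2-[(1R,4S,5S,7S)-7-{[tert-butyl(dimethyl)silyl]oxy}-4,8-dimethylspiro[4.5]dec-8-en-1-yl]-1-hydroxypropyl}-3-methylfuran-2(5H)-one (epimers at the two new centres) | CC1=CC(OC1=O)C(O)[C@@H](C)[C@H]2CC[C@H](C)[C@@]23CC=C(C)[C@@H](O[Si](C)(C)C(C)(C)C)C3
F17 | step 22 | (2S)-2-[(1R,4S,5S,7S)-7-{[tert-butyl(dimethyl)silyl]oxy}-4,8-dimethylspiro[4.5]dec-8-en-1-yl]-1-(4-methyl-5-oxo-2,5-dihydrofuran-2-yl)propyl methanesulfonate (epimers at the two new centres) | CC1=CC(OC1=O)C(OS(C)(=O)=O)[C@@H](C)[C@H]2CC[C@H](C)[C@@]23CC=C(C)[C@@H](O[Si](C)(C)C(C)(C)C)C3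
F18 | step 22 | (5Z)-5-{(2S)-2-[(1R,4S,5S,7S)-7-{[tert-butyl(dimethyl)silyl]oxy}-4,8-dimethylspiro[4.5]dec-8-en-1-yl]propylidene}-3-methylfuran-2(5H)-one | CC1=C/C(=C/[C@@H](C)[C@H]2CC[C@H](C)[C@@]23CC=C(C)[C@@H](O[Si](C)(C)C(C)(C)C)C3)OC1=O
F19 | step 22 | (5Z)-5-{(2S)-2-[(1R,4S,5S,7S)-7-hydroxy-4,8-dimethylspiro[4.5]dec-8-en-1-yl]propylidene}-3-methylfuran-2(5H)-one | CC1=C/C(=C/[C@@H](C)[C@H]2CC[C@H](C)[C@@]23CC=C(C)[C@@H](O)C3)OC1=O
A1 | alternative 1 | 2-[(1S,2S)-1-[(2Z)-3-iodobut-2-en-1-yl]-2-methyl-5-oxocyclopentyl]acetaldehyde | O=C2CC[C@H](C)[C@@]2(CC=O)C/C=C(/C)I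
A2 | alternative 1 | (4S,5S,7S)-7-hydroxy-4,8-dimethylspiro[4.5]dec-8-en-1-one | O=C2CC[C@H](C)[C@@]23CC=C(C)[C@@H](O)C3
A3 | alternative 2 | tert-butyl 2-(5-oxocyclopent-1-en-1-yl)acetate | O=C1CCC=C1CC(=O)OC(C)(C)C
A4 | alternative 2 | tert-butyl 2-[(1S,2S)-2-methyl-5-oxo-1-(prop-2-en-1-yl)cyclopentyl]acetate | O=C2CC[C@H](C)[C@@]2(CC(=O)OC(C)(C)C)CC=C
A5 | alternative 3 | 3-[(2S,3R)-1-(tert-butyldimethylsilyloxy)-2-methylhept-6-en-3-yl]cyclohex-2-en-1-one | CC(C)(C)[Si](C)(C)OC[C@@H](C)[C@@H](CCC=C)C1=CC(=O)CCC1
A6 | alternative 3 | (1R,4S,5S)-1-[(2S)-1-(tert-butyldimethylsilyloxy)propan-2-yl]-4-methylspiro[4.5]decan-7-one | CC(C)(C)[Si](C)(C)OC[C@@H](C)[C@H]2CC[C@H](C)[C@@]23CCCC(=O)C3
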